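The readings were generated by integration on assumed constants.

In a one-step world each starting material costs one coupling partner, and at 1.00 equiv the two would fall together along a plain second-order hyperbola. I began by testing that world against the two earlier runs.

| flask | starting material | coupling partner | capture agent | remark | time |
|---|---|---|---|---|---|
| Monday's | 0.54 M | 0.50 equiv | 0.162 M | run made earlier |  |
| Wednesday's | 0.54 M | 0.75 equiv | 0.162 M | run made earlier |  |
| gamma | 0.54 M | 1.00 equiv | 0.162 M |  | 2.0 h |
| delta | 0.54 M | 1.00 equiv | 0.162 M |  | 3.0 h |
| zeta | 0.54 M | 1.00 equiv | 0.162 M |  | 5.0 h |

| run | time / min | trapped intermediate / % | starting material / % | bis adduct / % | first product / % | triple product / % |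
|---|---|---|---|---|---|---|
| Monday's | 8.00 | 0 | 96.9 | 1.0 | 3.5 | 0 |
| Monday's | 20.0 | 0 | 93.5 | 0.9 | 5.6 | 0 |
| Monday's | 40.0 | 0 | 90.9 | 2.7 | 9.8 | 0 |
| Monday's | 90.0 | 0 | 81.5 | 3.9 | 17.2 | 0 |
| Wednesday's | 25.0 | 0 | 90.4 | 0.6 | 10.1 | 0.4 |
| Wednesday's | 50.0 | 1.7 | 83.3 | 0.6 | 17.3 | 0 |
| Wednesday's | 80.0 | 1.6 | 75.8 | 2.6 | 20.9 | 0 |
| Wednesday's | 90.0 | 0.8 | 72.1 | 5.0 | 20.4 | 0 |

(scatter of a reading: 1 percentage point)

- which of these there is most of at the end, counted by the starting material in it, gamma (starting material / first product / bis adduct / trapped intermediate)
- which of these there is most of at the end, counted by the starting material in it, delta (starting material / first product / bis adduct / trapped intermediate)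
- which of these there is most of at the end, counted by the starting material in it, zeta (starting material / first product / bis adduct / trapped intermediate)
- how much there is at the end of the one of these that leads, in percent of the starting material charged: gamma
- how much there is at the end of the one of these that leads, in percent of the starting material charged: delta
- how much there is at the end of the one of these that leads, in percent of the starting material charged: zeta

- the earlier runs were read with a standard deviation of 1 percentage point
- a reading or a percentage of triple product counts all its forms, free or not

The readings showed bis adduct, which I took to carry two partners. I therefore defined the surcharge q as the extra partner spent per starting material reacted, that is, bis adduct over first product plus bis adduct. At Wednesday's last reading, with 27.9% reacted, I read q as 0.197. I took bis adduct to grow out of first product, so I let q rise in proportion to conversion, with the slope 0.706, the surcharge per unit of conversion. Using the mean partner level of that run, I read 0.0115 /M/min for the first addition.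

With q held through a run at 1.00 equiv, the fraction of starting material left is a = q/(1+q−exp(−q·k·c·t)), where c is c(starting material) as charged. As q goes to zero this tends to the hyperbola.

I turned time first. The one-step world gave 57.2%, 47.1% and 34.8% for gamma, delta and zeta. Putting each conversion back through the slope and going round once more gave 59.9%, 52.2% and 44.4%. For zeta I reckoned first product at 30.1%, so in my reckoning starting material stayed ahead.

Next I turned the partner. Going from 0.75 equiv to 1.00 equiv raises the opening rate by a factor of 1.33. In zeta, with the surcharge, I reckoned 18.8% of the partner left, less than the 44.4% of starting material, so in my reckoning the partner was the limiting reagent. The capture agent stood at 0.162 M in both earlier runs, so the readings gave me no slope for it.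

The forecast gave 58%, 49% and 40% and, differing from me at zeta, put first product ahead in “a near tie”.

Gamma ended with starting material ahead at 59.5%, delta at 51.8%, and zeta at 44.2% against 30.9% of first product.

    starting material + coupling partner → first product (k = 0.0116 /M/min)
    coupling partner + first product → bis adduct (k = 0.0161 /M/min)
    coupling partner + bis adduct → triple product (k = 0.0115 /M/min)
    bis adduct + capture agent → trapped intermediate (k = 0.0281 /M/min)
    crystals ⇌ triple product, rate k5*(cs5 - [triple product]) while solid is left; crystals form when [triple product] > cs5 (solubility = 5.70 mM, k = 0.914 /min)
    coupling partner → decomposition product (k = 2.83 × 10⁻⁵ /min)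

In delta, half the first addition's turnover up to the end was done by 0.865 h, with 2.4 h as the partner's half-life by that step at that moment. In delta, the step from bis adduct to trapped intermediate had 2.9% of its turnover up to the end behind it at 0.600 h, and trapped intermediate ended at 4.53%. In zeta, the partner spent per starting material reacted exceeded one by 0.539, above my 0.460. For delta's neighbour, charged with 0.22 M of starting material, the same two rounds with the slope gave 68.6%, then 69.7%, and that flask held 69.5% of starting material.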